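**Plan**
The C2–C6 chain with its two ketones (C3 and C5), lying between the styryl carbon C1 on ring A and the benzylic carbon C7 on ring B, is treated as a decarboxylated 4-hydroxy-6-styryl-2-pyrone. Putting CO2 back on C6 and lactonising it onto the C3 oxygen gives a 3-benzylpyrone in which pyrone C3 is target C6.
Pyrone C3 sits between the lactone carbon C2 and the enolic carbon C4 and is the one doubly activated carbon, so the retrosynthesis cuts C6–C7 there (vanillin plus a hydride donor). It then cuts C3–C4, between the feruloyl carbon and the γ-carbon of an acetoacetate equivalent.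
Forward: silyl-protected ferulic acid acylates a dioxinone (C3–C4), heating closes the pyrone (the only ring formed, and a temporary one), and the phenol is freed. The pyrone is then reductively benzylated at C3 with vanillin (C6–C7), and hot water opens the lactone with loss of CO2.
Stereochemistry: the target has no stereocentre; the E-C1=C2 alkene comes from ferulic acid and is carried through unchanged.

Key step: step 5

Remark: the chain is numbered C1 (styryl carbon on ring A) to C7 (benzylic carbon on ring B). The target is drawn as the diketone although it should exist largely as enol tautomers. 2,2,6-Trimethyl-4H-1,3-dioxin-4-one is used as the commercial acetoacetate equivalent because it allows a neutral, thermal pyrone closure. TBS = tert-butyldimethylsilyl.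

**Step 1**
Reactants: 1 ferulic acid
Product: 3 (E)-3-[4-(tert-butyldimethylsilyloxy)-3-methoxyphenyl]prop-2-enoic acid (O-TBS ferulic acid), via bis-silylated ferulic acid 2 (not isolated)
Conditions: TBSCl (2.3 equiv), imidazole (5 equiv), DMF, rt; then AcOH/THF/H2O (3:1:1), rt
Reagents that add atoms: TBSCl, CC(C)(C)[Si](C)(C)Cl
Why: Silylation with TBSCl and imidazole caps both the phenol and the acid, and selective hydrolysis of the much more labile silyl ester by aqueous acetic acid leaves the aryl silyl ether, which later keeps a phenoxide out of the enolate acylation.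

**Step 2**
Reactants: 3 O-TBS ferulic acid; 4 2,2,6-trimethyl-4H-1,3-dioxin-4-one
Product: 6 keto-dioxinone 6-[(E)-4-[4-(tert-butyldimethylsilyloxy)-3-methoxyphenyl]-2-oxobut-3-en-1-yl]-2,2-dimethyl-4H-1,3-dioxin-4-one, via acyl imidazolide 5 (not isolated)
Conditions: CDI (1.1 equiv), THF, rt; then added to the lithium dienolate from 4 (3.0 equiv) and LiN(SiMe3)2 (3.0 equiv), THF, −78 to −40 °C; aq. NH4Cl
Reagents that add atoms: none
Why: CDI activation gives the N-acylimidazole, and Claisen-type C-acylation of the dioxinone lithium dienolate should occur at its γ-carbon (the exocyclic CH2) as it does with acyl azoles and acid chlorides, the extra equivalents of dienolate absorbing the imidazole N–H and the acidic methylene of the product.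

**Step 3**
Reactants: 6 keto-dioxinone
Product: 8 6-[(E)-2-[4-(tert-butyldimethylsilyloxy)-3-methoxyphenyl]ethenyl]-4-hydroxy-2H-pyran-2-one, via acylketene 7 (not isolated)
Conditions: toluene (0.05 M), 110 °C
Reagents that add atoms: none
Why: Thermal retro-[4+2] loss of acetone from the dioxinone releases an acylketene that the enol oxygen of the styryl ketone captures in a six-membered lactonisation, the standard conversion of 6-(2-oxoalkyl)dioxinones into 6-substituted 4-hydroxy-2-pyrones, under neutral conditions that spare the silyl ether and the E-alkene.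

**Step 4**
Reactants: 8 silyl-protected styrylpyrone
Product: 9 4-hydroxy-6-[(E)-2-(4-hydroxy-3-methoxyphenyl)ethenyl]-2H-pyran-2-one
Conditions: Bu4NF (1.2 equiv), AcOH (1.5 equiv), THF, 0 °C to rt; dilute HCl work-up
Reagents that add atoms: none
Why: Fluoride-mediated cleavage of an aryl silyl ether, buffered with acetic acid so that the acidic pyrone and the styryl unit meet no strong base.

**Step 5**
Reactants: 9 styrylpyrone; 10 vanillin; 11 Hantzsch ester (diethyl 2,6-dimethyl-1,4-dihydropyridine-3,5-dicarboxylate)
Product: 13 4-hydroxy-3-(4-hydroxy-3-methoxybenzyl)-6-[(E)-2-(4-hydroxy-3-methoxyphenyl)ethenyl]-2H-pyran-2-one, via benzylidene pyrandione 12 (not isolated)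
Conditions: 10 (1.05 equiv), 11 (1.2 equiv), L-proline (20 mol%), EtOH, 40 °C, argon, dark
Reagents that add atoms: none
Why: L-Proline converts vanillin into an iminium ion, the enolic C3 of pyrone 9 adds to it, and loss of proline leaves the 3-benzylidene-pyran-2,4-dione 12, whose exocyclic alkene bears two acceptor carbonyls and so accepts hydride from Hantzsch ester 11 at the benzylic carbon, protonation of the pyronate then giving 13 with the C6–C7 bond (target numbering) in place. The closest known reaction type is the amine-catalysed three-component reductive alkylation (Knoevenagel condensation followed by transfer hydrogenation) of cyclic 1,3-dicarbonyl CH-acids such as 4-hydroxycoumarin and 4-hydroxy-6-methyl-2-pyrone with aldehydes and Hantzsch ester. No ring is closed and no stereocentre is formed. Site selectivity for C3 over C5 is needed, and C3 is the only carbon flanked by both oxygenated carbons C2 and C4. Chemoselectivity for the benzylidene over the styryl alkene is needed, and only the doubly activated benzylidene dione is a strong enough hydride acceptor for Hantzsch ester, so the E-styryl unit should stay untouched. Mono-benzylation is secured by having 11 present from the start, so that reduction intercepts 12 before a second pyrone adds, an addition that is in any case reversible.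

**Step 6**
Reactants: 13 3-benzylated styrylpyrone
Product: 15 dihydrocurcumin [(1E)-1,7-bis(4-hydroxy-3-methoxyphenyl)hept-1-ene-3,5-dione], via dioxo acid 14 (not isolated)
Conditions: degassed H2O/1,4-dioxane (1:1), 110 °C (sealed tube), argon
Reagents that add atoms: water, O
Why: Water opens the 4-hydroxy-2-pyrone through its 2,4-dione tautomer (a cyclic enol ester) to the 2-benzyl-3,5-dioxo acid, which as a β-keto acid loses CO2 at the reaction temperature, the same hydrolytic ring opening and decarboxylation that turns triacetic acid lactone and its 3-alkyl derivatives into 1,3-diketones in hot water.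

**Compound list**
1 | ferulic acid, (E)-3-(4-hydroxy-3-methoxyphenyl)prop-2-enoic acid | COc1cc(/C=C/C(=O)O)ccc1O | starting material
2 | tert-butyldimethylsilyl (E)-3-[4-(tert-butyldimethylsilyloxy)-3-methoxyphenyl]prop-2-enoate | COc1cc(/C=C/C(=O)O[Si](C)(C)C(C)(C)C)ccc1O[Si](C)(C)C(C)(C)C | intermediate (not isolated)
3 | (E)-3-[4-(tert-butyldimethylsilyloxy)-3-methoxyphenyl]prop-2-enoic acid | COc1cc(/C=C/C(=O)O)ccc1O[Si](C)(C)C(C)(C)C | intermediate
4 | 2,2,6-trimethyl-4H-1,3-dioxin-4-one | CC1=CC(=O)OC(C)(C)O1 | starting material
5 | (E)-3-[4-(tert-butyldimethylsilyloxy)-3-methoxyphenyl]-1-(1H-imidazol-1-yl)prop-2-en-1-one | COc1cc(/C=C/C(=O)n2ccnc2)ccc1O[Si](C)(C)C(C)(C)C | intermediate (not isolated)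
6 | 6-[(E)-4-[4-(tert-butyldimethylsilyloxy)-3-methoxyphenyl]-2-oxobut-3-en-1-yl]-2,2-dimethyl-4H-1,3-dioxin-4-one | COc1cc(/C=C/C(=O)CC2=CC(=O)OC(C)(C)O2)ccc1O[Si](C)(C)C(C)(C)C | intermediate
7 | (6E)-7-[4-(tert-butyldimethylsilyloxy)-3-methoxyphenyl]hepta-1,6-diene-1,3,5-trione (acylketene) | COc1cc(/C=C/C(=O)CC(=O)C=C=O)ccc1O[Si](C)(C)C(C)(C)C | intermediate (not isolated)
8 | 6-[(E)-2-[4-(tert-butyldimethylsilyloxy)-3-methoxyphenyl]ethenyl]-4-hydroxy-2H-pyran-2-one | COc1cc(/C=C/C2=CC(O)=CC(=O)O2)ccc1O[Si](C)(C)C(C)(C)C | intermediate
9 | 4-hydroxy-6-[(E)-2-(4-hydroxy-3-methoxyphenyl)ethenyl]-2H-pyran-2-one | COc1cc(/C=C/C2=CC(O)=CC(=O)O2)ccc1O | intermediate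
10 | vanillin, 4-hydroxy-3-methoxybenzaldehyde | COc1cc(C=O)ccc1O | starting material
11 | Hantzsch ester, diethyl 2,6-dimethyl-1,4-dihydropyridine-3,5-dicarboxylate | CCOC(=O)C1=C(C)NC(C)=C(C(=O)OCC)C1 | starting material
12 | 3-(4-hydroxy-3-methoxybenzylidene)-6-[(E)-2-(4-hydroxy-3-methoxyphenyl)ethenyl]-2H-pyran-2,4(3H)-dione (geometry of the exocyclic alkene not defined) | COc1cc(/C=C/C2=CC(=O)C(=Cc3ccc(O)c(OC)c3)C(=O)O2)ccc1O | intermediate (not isolated)
13 | 4-hydroxy-3-(4-hydroxy-3-methoxybenzyl)-6-[(E)-2-(4-hydroxy-3-methoxyphenyl)ethenyl]-2H-pyran-2-one | COc1cc(/C=C/C2=CC(O)=C(Cc3ccc(O)c(OC)c3)C(=O)O2)ccc1O | intermediate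
14 | (6E)-2-(4-hydroxy-3-methoxybenzyl)-7-(4-hydroxy-3-methoxyphenyl)-3,5-dioxohept-6-enoic acid (racemic at C2) | COc1cc(/C=C/C(=O)CC(=O)C(Cc2ccc(O)c(OC)c2)C(=O)O)ccc1O | intermediate (not isolated)
15 | dihydrocurcumin, (1E)-1,7-bis(4-hydroxy-3-methoxyphenyl)hept-1-ene-3,5-dione | COc1cc(/C=C/C(=O)CC(=O)CCc2ccc(O)c(OC)c2)ccc1O | target

**Step count**
Total: 6 steps. Longest linear sequence: 6 steps, from ferulic acid 1 to 15; compound 4 enters at step 2, and 10 and 11 enter at step 5.

**Steps most likely to fail**

Step 5. The electron-rich aldehyde may condense slowly, and hydride transfer to the push–pull benzylidene may be slow. A second pyrone could then add in Michael fashion and drain material into a bis(pyronyl)methane. The fallback sets out from 9 and forms the same C–C bond without a benzylidene or a hydride donor. Vanillin 10 is reduced with NaBH4 in MeOH to vanillyl alcohol (4-hydroxy-3-methoxybenzyl alcohol) F1. Pyrone 9 is then C3-benzylated with F1 under Brønsted acid catalysis (cat. TsOH, 1,4-dioxane, 80 °C, slow addition of F1). Ionisation of F1 to the para-quinone methide or benzylic cation and Friedel–Crafts-type capture by C3 is the dehydrative benzylation known for 4-hydroxycoumarins with benzylic alcohols. The fallback returns to the route at 13.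

Step 6. The conjugated, C3-substituted pyrone may open slowly, so that prolonged heating brings on retro-Claisen cleavage of the liberated diketone or hydration and retro-aldol scission of the enone. The fallback sets out from 13 and separates ring opening from loss of the carboxyl carbon. Chelation-assisted methanolysis with Mg(OMe)2 in MeOH at reflux, the alkoxide opening used to turn 4-hydroxy-2-pyrones into 3,5-dioxo esters, should give methyl (6E)-2-(4-hydroxy-3-methoxybenzyl)-7-(4-hydroxy-3-methoxyphenyl)-3,5-dioxohept-6-enoate F2. Krapcho demethoxycarbonylation of this β-keto ester (LiCl, wet DMSO, about 120 °C) then returns to the route at 15.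

Step 2. The dienolate may attack through its α-carbon or add in conjugate fashion to the cinnamoyl unit, or the dioxinone ring may be opened by the imidazolide anion that is released, giving mixtures instead of clean γ-C-acylation. The fallback sets out from 3, still through imidazolide 5, and uses an open-chain nucleophile that can react only at its terminal carbon. The dianion of methyl acetoacetate (NaH, then n-BuLi, THF, 0 to −78 °C) is acylated to methyl (E)-7-[4-(tert-butyldimethylsilyloxy)-3-methoxyphenyl]-3,5-dioxohept-6-enoate F3. Base-mediated lactonisation (DBU, toluene, reflux) then returns to the route at 8. If DBU and the methanol released also remove the silyl group, the product would be 9, one step further on.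

**Further compounds**
F1 | step 5 | vanillyl alcohol, 4-hydroxy-3-methoxybenzyl alcohol | COc1cc(CO)ccc1O
F2 | step 6 | methyl (6E)-2-(4-hydroxy-3-methoxybenzyl)-7-(4-hydroxy-3-methoxyphenyl)-3,5-dioxohept-6-enoate (racemic at C2) | COC(=O)C(Cc1ccc(O)c(OC)c1)C(=O)CC(=O)/C=C/c1ccc(O)c(OC)c1
F3 | step 2 | methyl (E)-7-[4-(tert-butyldimethylsilyloxy)-3-methoxyphenyl]-3,5-dioxohept-6-enoate | COC(=O)CC(=O)CC(=O)/C=C/c1ccc(O[Si](C)(C)C(C)(C)C)c(OC)c1
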